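## Structural features

The target is a flavanone: an aromatic ring A (C4a, C5, C6, C7, C8, C8a) fused to a dihydropyranone ring C (O1, C2, C3, C4), with an aryl ring B joined through C1′ to C2. Ring A carries no hydrogen: C5 bears a hydroxyl hydrogen-bonded to the C4 carbonyl, and C6, C7 and C8 bear methoxyl groups. Ring B is a 2-hydroxy-6-methoxyphenyl group, so both positions ortho to the C2–C1′ bond are oxygenated and C2 is crowded. C2 is the only stereocentre (S), with no neighbouring stereocentre. It is benzylic, bonded to the ring oxygen and β to the ketone. Base can therefore open ring C to the 2′-hydroxychalcone, and acid can ionise the C2–O1 bond, helped by the two ortho oxygen donors of ring B; either event racemises the compound. Other fragile points are the oxidisable para-methoxyphenol of ring A and the methyl ethers that a Lewis acid held in the C5–O/C4=O chelate could cleave. The real difficulty is twofold: a hexasubstituted ring A in which one of four adjacent oxygens must be a free hydroxyl at a defined position, and a stereocentre that must be set and kept beside a di-ortho-substituted arene. The key step uses the correspondence of C5, C6, C7 and C8 (with their oxygens) to the four carbons of a squaric ester, and of the C4a=C8a bond to the enol ether double bond of a dihydropyran that already is ring C.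

## Logic of the disconnections

16 ⇒ 15. No skeletal bond is cut; the C4 carbonyl is taken back to a secondary benzylic alcohol. Ring C must pass through the key step as an enol ether, which is only possible with C4 at the alcohol level. The gain is that the β-aryloxy ketone that makes C2 labile exists only in the final compound. The forward step must oxidise one benzylic alcohol beside two free phenols under neutral conditions.

15 ⇒ 14. The O–Si bonds at the C4 oxygen and at the ring B oxygen are restored. Using one kind of silyl group on both lets a single fluoride treatment give 15, and no Lewis acid is needed late in the route. The forward step must use buffered fluoride so that the electron-rich phenoxides are not held under basic conditions.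

14 ⇒ 11 (through 13 and 12). The C4a–C5 bond is cut and ring A is folded back into a four-membered ring attached at C8a. This replaces a hexasubstituted benzene with differentiated oxygens by an adduct of two simple pieces. The C5 hydroxyl is free because it derives from the ring carbonyl of 11, whereas the C8 oxygen is already methylated. The forward step demands that ring opening of 11 turns the pyranyl group toward the ketene, and that the C4 silyloxy group survives the heating.

11 ⇒ 7 + 8 (through 10 and 9). The C8–C8a bond and the O–CH3 bond of the carbinol oxygen are cut. 8 is a symmetrical electrophile that supplies all four oxygenated carbons of ring A, so no regiochemical question arises in the addition. 7 supplies ring C with C2 already set. The forward step demands metalation of 7 at the enol ether carbon only, mono-addition to 8, and capture of the tertiary alkoxide before it can rearrange.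

7 ⇒ 6 ⇒ 5. The C4 O–Si bond is removed, then the C4–H bond, which returns the allylic alcohol to a vinylogous ester. These are functional group changes that connect the metalation substrate to a hetero-Diels–Alder adduct. The forward steps demand 1,2-selective reduction and a silyl group inert to alkyllithium; the C4 configuration is of no lasting consequence.

5 ⇒ 2 + 3 (through 4). The C2–C3 bond and the bond from O1 to the enol ether carbon (the future C8a) are cut. This sets C2 from an achiral aldehyde by catalyst control and delivers ring C with its C4 oxygen in one operation. The forward step demands facial selectivity on an aldehyde flanked by two ortho substituents.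

2 ⇒ 1. The aryl O–Si bond is cut. The free phenol would bind the titanium catalyst and consume alkyllithium, so it is masked at the outset with the group that is removed together with the C4 silyl ether.

## Other disconnections considered

Alternative 1: The cut is O1–C8a together with C4–C4a. In the forward step, CsF would convert 3,4,5,6-tetramethoxy-2-(trimethylsilyl)phenyl triflate A2 into the symmetric aryne A4. The alkoxide of methyl (S)-3-[2-(benzyloxy)-6-methoxyphenyl]-3-hydroxypropanoate A3 would add to it, and the aryl anion would close ring C on the ester to give the chromanone A1.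
- In favour: the aryne is symmetric, so there is no regiochemical issue, and the union is convergent. C2 would be set beforehand in A3 by asymmetric hydrogenation of a β-keto ester or by an aldol reaction; on the reliability of the stereo-defining step this is the equal of the chosen plan, and probably its better.
- Against: a secondary aliphatic alkoxide is a much weaker aryne trap than a phenoxide. Under the basic conditions A3 can undergo retro-aldol cleavage or dehydration to the cinnamate, both of which erase C2. The aryl anion may be protonated before it acylates. A2 needs its own multistep preparation.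
- Comparison: A1 carries a methyl ether at C5, so a chelation-directed Lewis acid demethylation and a debenzylation must follow. The former exposes C2 to the conditions the chosen plan avoids, whereas the squarate route delivers the C5 hydroxyl free. Ring construction is one step in both plans; overall step count would be similar or higher.

Alternative 2: The cut is C1′–C6′ and C2′–C3′ of ring B. In the forward step, cyclobut-2-enone A7 and the siloxyalkyne (S)-5,6,7,8-tetramethoxy-2-[(triisopropylsilyloxy)ethynyl]chroman-4-one A6 would be heated. A Danheiser benzannulation would then build ring B as A5, with a free hydroxyl and a silyloxy group on the two carbons flanking C1′.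
- In favour: the annulation places both ring B oxygens correctly and delivers them differentiated, so methylation followed by desilylation maps directly onto the 2′-hydroxy-6′-methoxy pattern. On this point it equals the way the chosen plan differentiates the ring A oxygens. The mechanism is a pericyclic cascade of the same family, run at similar temperatures.
- Against: the key step is spent on the simplest ring, which is available intact as a commercial aldehyde, and the hexasubstituted ring A is left to classical chemistry. A6 needs an enantioenriched 2-alkynylchromanone whose propargylic C2 is prone to ring opening, plus a sensitive ynol silyl ether. A7 is volatile and unstable.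
- Comparison: A5 again has a C5 methyl ether to be cleaved selectively. The route would be clearly longer than the chosen one.

Alternative 3: The cut is O1–C2 and C3–C4. In the forward step, a chiral Brønsted acid would ionise 2-(dimethoxymethyl)-3,4,5,6-tetramethoxyphenol A9 to the 4-methoxy ortho-quinone methide A11. This would add 1-(benzyloxy)-3-methoxy-2-vinylbenzene A10 in a hetero-Diels–Alder reaction to give the chroman A8 with C2 set.
- In favour: it is the most convergent of the four plans. Both arenes arrive intact, ring C and C2 are made in one catalytic step, and the C4 oxygen is installed at the same time. In step count to the flavan core it is better than the chosen plan.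
- Against: the vinyl group of A10 is twisted out of conjugation by its two ortho substituents, which lowers its reactivity and makes facial control by the catalyst uncertain. A11 is hindered by the C5 methoxyl. A9 needs a multistep preparation.
- Comparison: the C4 methyl ether of A8 is at the wrong oxidation level. Converting it to the ketone needs hydride abstraction or acid ionisation on a very electron-rich chroman whose C2 is acid-labile. C5 demethylation and debenzylation then follow. The chosen plan carries C4 as a silyl ether released by fluoride, and the C5 hydroxyl appears free.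

Key step: step 6

Design remarks:
- The cis 2,4-disubstituted pyran and chroman intermediates are (2S,4S) throughout.
- Both hydroxyl masks are triisopropylsilyl ethers. A tert-butyldimethylsilyl ether offers Si–CH3 protons to t-BuLi. An alkyl ether on ring B would need a Lewis acid on the finished flavanone.
- Assumption: the (S)-BINOL–Ti(OiPr)4 catalyst is taken to attack the aldehyde face that leads to (S)-5; should the sense prove opposite, (R)-BINOL is used with no other change.

## Route

Step 1
Reactants: 1 2-hydroxy-6-methoxybenzaldehyde
Product: 2 2-methoxy-6-(triisopropylsilyloxy)benzaldehyde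
Conditions: TIPSCl, imidazole, DMF, rt
Reagents that add atoms: chlorotriisopropylsilane, CC(C)[Si](Cl)(C(C)C)C(C)C
Why: Silylation of a phenol; the triisopropylsilyl ether has no acidic Si–CH3 or O–CH2 protons, does not direct ortho-metalation, tolerates the organolithium and thermal steps, and keeps the phenol from binding the titanium catalyst of step 2.

Step 2
Reactants: 2 2-methoxy-6-(triisopropylsilyloxy)benzaldehyde; 3 trans-1-methoxy-3-(trimethylsilyloxy)buta-1,3-diene
Product: 5 (S)-2-[2-methoxy-6-(triisopropylsilyloxy)phenyl]-2,3-dihydro-4H-pyran-4-one, via Mukaiyama aldol silyl ether 4 (not isolated)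
Conditions: (S)-BINOL (20 mol %), Ti(OiPr)4 (10 mol %), 4 Å MS, Et2O, −20 °C; then TFA (cat.), CH2Cl2, 0 °C
Reagents that add atoms: none
Why: Catalytic asymmetric hetero-Diels–Alder reaction that proceeds as a Mukaiyama aldol addition followed by acid cyclisation with loss of methanol; the chiral BINOL–titanium complex shields one face of the coordinated aldehyde and so sets C2, and the acid contact is kept short and cold to avoid ionising the new benzylic C–O bond.

Step 3
Reactants: 5 (S)-2-[2-methoxy-6-(triisopropylsilyloxy)phenyl]-2,3-dihydro-4H-pyran-4-one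
Product: 6 (2S,4S)-2-[2-methoxy-6-(triisopropylsilyloxy)phenyl]-3,4-dihydro-2H-pyran-4-ol
Conditions: NaBH4, CeCl3·7H2O, MeOH, −78 → −40 °C
Reagents that add atoms: none
Why: Luche reduction gives 1,2-addition to the vinylogous ester carbonyl; axial hydride delivery on the half-chair with a pseudo-equatorial aryl group should give the 2,4-cis alcohol, and since C4 is oxidised again in step 8 its configuration only matters for handling single isomers.

Step 4
Reactants: 6 (2S,4S)-2-[2-methoxy-6-(triisopropylsilyloxy)phenyl]-3,4-dihydro-2H-pyran-4-ol
Product: 7 (2S,4S)-2-[2-methoxy-6-(triisopropylsilyloxy)phenyl]-4-(triisopropylsilyloxy)-3,4-dihydro-2H-pyran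
Conditions: TIPSOTf, 2,6-lutidine, CH2Cl2, −78 → 0 °C
Reagents that add atoms: triisopropylsilyl trifluoromethanesulfonate, CC(C)[Si](OS(=O)(=O)C(F)(F)F)(C(C)C)C(C)C
Why: Silylation of an allylic alcohol under buffered conditions that avoid Ferrier-type ionisation of the enol ether; the triisopropylsilyl group removes the competing silyl-methyl metalation that a tert-butyldimethylsilyl ether would show in step 5.

Step 5
Reactants: 7 (2S,4S)-2-[2-methoxy-6-(triisopropylsilyloxy)phenyl]-4-(triisopropylsilyloxy)-3,4-dihydro-2H-pyran; 8 dimethyl squarate (3,4-dimethoxycyclobut-3-ene-1,2-dione)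
Product: 11 2,3,4-trimethoxy-4-[(2S,4S)-2-[2-methoxy-6-(triisopropylsilyloxy)phenyl]-4-(triisopropylsilyloxy)-3,4-dihydro-2H-pyran-6-yl]cyclobut-2-en-1-one, via C6-lithio dihydropyran 9 (not isolated), via lithium alkoxide adduct 10 (not isolated)
Conditions: t-BuLi (1.5 equiv), THF, −78 → 0 °C; cannulated into 8 (1.3 equiv), THF, −78 °C; MeOTf, −78 → 0 °C
Reagents that add atoms: methyl trifluoromethanesulfonate, COS(=O)(=O)C(F)(F)F
Why: α-Lithiation of a cyclic enol ether (as for silyl-protected glycals), 1,2-addition of the vinyllithium to one carbonyl of the squarate, and O-methylation of the tertiary alkoxide in the same flask; the C2–H bond lies in the plane of the di-ortho-substituted arene and is poorly acidified, inverse addition to excess 8 favours mono-addition, and the new carbinol centre forms as both epimers, which converge in step 6.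

Step 6
Reactants: 11 2,3,4-trimethoxy-4-[(2S,4S)-2-[2-methoxy-6-(triisopropylsilyloxy)phenyl]-4-(triisopropylsilyloxy)-3,4-dihydro-2H-pyran-6-yl]cyclobut-2-en-1-one
Product: 14 (2S,4S)-6,7,8-trimethoxy-2-[2-methoxy-6-(triisopropylsilyloxy)phenyl]-4-(triisopropylsilyloxy)chroman-5-ol, via dienylketene 12 (not isolated), via cyclohexadienone tautomer 13 (not isolated)
Conditions: toluene (degassed, 0.02 M), 110 °C
Reagents that add atoms: none
Why: Heating should cleave the bond between the carbonyl carbon and the sp3 carbon of the cyclobutenone by conrotatory 4π ring opening to give the (Z)-dienylketene 12. Its ketene carbon and pyran C5 are the termini of a hexatriene, and thermal disrotatory 6π electrocyclisation forms C4a–C5 to give the cyclohexa-2,4-dienone 13, which aromatises by shift of the C4a hydrogen to oxygen. The closest known reaction type is the thermal ring expansion of squarate-derived 4-alkenyl-4-alkoxycyclobutenones to para-alkoxyphenols (Moore rearrangement), which includes cyclic enol ethers as the alkenyl group. Ring A is thus closed in a 6π electrocyclic mode onto the preformed ring C, and only the four-membered ring is opened. No new stereocentre survives: the sp3 C4a of 13 is erased on aromatisation and both carbinol epimers of 11 give the same ketene. The selectivity needed is torquoselectivity, secured by the methoxy donor on the sp3 carbon, which rotates outward and thereby turns the pyranyl group inward toward the ketene. Regiochemistry follows from connectivity, the ring carbonyl of 11 becoming the free C5 hydroxyl and the methylated carbinol carbon becoming C8. C2 and C4 are remote sp3 centres and the neutral, dilute, oxygen-free medium should leave them and both silyl ethers untouched.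

Step 7
Reactants: 14 (2S,4S)-6,7,8-trimethoxy-2-[2-methoxy-6-(triisopropylsilyloxy)phenyl]-4-(triisopropylsilyloxy)chroman-5-ol
Product: 15 (2S,4S)-2-(2-hydroxy-6-methoxyphenyl)-6,7,8-trimethoxychromane-4,5-diol
Conditions: TBAF, AcOH, THF, 0 °C → rt, under argon
Reagents that add atoms: none
Why: Fluoride-mediated cleavage of the aryl and the secondary alkyl silyl ether in one operation; acetic acid buffering keeps the electron-rich phenols protonated and avoids base at the benzylic positions.

Step 8
Reactants: 15 (2S,4S)-2-(2-hydroxy-6-methoxyphenyl)-6,7,8-trimethoxychromane-4,5-diol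
Product: 16 (S)-5-hydroxy-2-(2-hydroxy-6-methoxyphenyl)-6,7,8-trimethoxychroman-4-one
Conditions: activated MnO2, CH2Cl2, rt
Reagents that add atoms: none
Why: Selective oxidation of a benzylic alcohol by MnO2 under neutral conditions, a reagent that converts hydroxybenzylic alcohols to the carbonyl compounds without attacking the phenol; the product is stabilised by the C5–OH/C4=O hydrogen bond, and C2 sees neither acid nor base.

## Compound list

1 | 2-hydroxy-6-methoxybenzaldehyde | COc1cccc(O)c1C=O | starting material
2 | 2-methoxy-6-(triisopropylsilyloxy)benzaldehyde | COc1cccc(O[Si](C(C)C)(C(C)C)C(C)C)c1C=O | intermediate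
3 | trans-1-methoxy-3-(trimethylsilyloxy)buta-1,3-diene | CO/C=C/C(=C)O[Si](C)(C)C | starting material
4 | (S,E)-1-methoxy-5-[2-methoxy-6-(triisopropylsilyloxy)phenyl]-5-(trimethylsilyloxy)pent-1-en-3-one (not isolated) | COc1cccc(O[Si](C(C)C)(C(C)C)C(C)C)c1[C@@H](O[Si](C)(C)C)CC(=O)/C=C/OC | intermediate
5 | (S)-2-[2-methoxy-6-(triisopropylsilyloxy)phenyl]-2,3-dihydro-4H-pyran-4-one | COc1cccc(O[Si](C(C)C)(C(C)C)C(C)C)c1[C@@H]1CC(=O)C=CO1 | intermediate
6 | (2S,4S)-2-[2-methoxy-6-(triisopropylsilyloxy)phenyl]-3,4-dihydro-2H-pyran-4-ol | COc1cccc(O[Si](C(C)C)(C(C)C)C(C)C)c1[C@@H]1C[C@H](O)C=CO1 | intermediate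
7 | (2S,4S)-2-[2-methoxy-6-(triisopropylsilyloxy)phenyl]-4-(triisopropylsilyloxy)-3,4-dihydro-2H-pyran | COc1cccc(O[Si](C(C)C)(C(C)C)C(C)C)c1[C@@H]1C[C@H](O[Si](C(C)C)(C(C)C)C(C)C)C=CO1 | intermediate
8 | dimethyl squarate (3,4-dimethoxycyclobut-3-ene-1,2-dione) | COC1=C(OC)C(=O)C1=O | starting material
9 | [(2S,4S)-2-[2-methoxy-6-(triisopropylsilyloxy)phenyl]-4-(triisopropylsilyloxy)-3,4-dihydro-2H-pyran-6-yl]lithium (not isolated) | COc1cccc(O[Si](C(C)C)(C(C)C)C(C)C)c1[C@@H]1C[C@H](O[Si](C(C)C)(C(C)C)C(C)C)C=C([Li])O1 | intermediate
10 | lithium 2,3-dimethoxy-1-[(2S,4S)-2-[2-methoxy-6-(triisopropylsilyloxy)phenyl]-4-(triisopropylsilyloxy)-3,4-dihydro-2H-pyran-6-yl]-4-oxocyclobut-2-en-1-olate (not isolated) | COc1cccc(O[Si](C(C)C)(C(C)C)C(C)C)c1[C@@H]1C[C@H](O[Si](C(C)C)(C(C)C)C(C)C)C=C(O1)C1(O[Li])C(OC)=C(OC)C1=O | intermediate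
11 | 2,3,4-trimethoxy-4-[(2S,4S)-2-[2-methoxy-6-(triisopropylsilyloxy)phenyl]-4-(triisopropylsilyloxy)-3,4-dihydro-2H-pyran-6-yl]cyclobut-2-en-1-one (both epimers at the cyclobutenone sp3 carbon) | COc1cccc(O[Si](C(C)C)(C(C)C)C(C)C)c1[C@@H]1C[C@H](O[Si](C(C)C)(C(C)C)C(C)C)C=C(O1)C1(OC)C(OC)=C(OC)C1=O | intermediate
12 | (3Z)-2,3,4-trimethoxy-4-[(2S,4S)-2-[2-methoxy-6-(triisopropylsilyloxy)phenyl]-4-(triisopropylsilyloxy)-3,4-dihydro-2H-pyran-6-yl]buta-1,3-dien-1-one (not isolated) | COc1cccc(O[Si](C(C)C)(C(C)C)C(C)C)c1[C@@H]1C[C@H](O[Si](C(C)C)(C(C)C)C(C)C)C=C(O1)/C(OC)=C(OC)\C(OC)=C=O | intermediate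
13 | (2S,4S)-6,7,8-trimethoxy-2-[2-methoxy-6-(triisopropylsilyloxy)phenyl]-4-(triisopropylsilyloxy)-2,3,4,4a-tetrahydro-5H-chromen-5-one (not isolated) | COc1cccc(O[Si](C(C)C)(C(C)C)C(C)C)c1[C@@H]1C[C@H](O[Si](C(C)C)(C(C)C)C(C)C)C2C(=O)C(OC)=C(OC)C(OC)=C2O1 | intermediate
14 | (2S,4S)-6,7,8-trimethoxy-2-[2-methoxy-6-(triisopropylsilyloxy)phenyl]-4-(triisopropylsilyloxy)chroman-5-ol | COc1cccc(O[Si](C(C)C)(C(C)C)C(C)C)c1[C@@H]1C[C@H](O[Si](C(C)C)(C(C)C)C(C)C)c2c(O)c(OC)c(OC)c(OC)c2O1 | intermediate
15 | (2S,4S)-2-(2-hydroxy-6-methoxyphenyl)-6,7,8-trimethoxychromane-4,5-diol | COc1cccc(O)c1[C@@H]1C[C@H](O)c2c(O)c(OC)c(OC)c(OC)c2O1 | intermediate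
16 | (S)-5-hydroxy-2-(2-hydroxy-6-methoxyphenyl)-6,7,8-trimethoxychroman-4-one | COc1cccc(O)c1[C@@H]1CC(=O)c2c(O)c(OC)c(OC)c(OC)c2O1 | target

## Step count and risk

Total step count: 8. Longest linear sequence: 8 steps (1 → 2 → 5 → 6 → 7 → 11 → 14 → 15 → 16); 3 and 8 are purchased.

Least certain steps:

Step 6 (key step).
- Risk: the electrocyclic sequence itself has close analogy. The likely failure is thermal expulsion of the C4 silyloxy group from the newly formed ortho-hydroxybenzylic ether (ortho-quinone methide formation) at the temperature needed for ring opening. Capture of the dienylketene by traces of water before it closes is a second possibility.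
- Fallback: the ring expansion is moved to the ketone oxidation level, setting out from 11 and rejoining the route at 16.
  - Buffered fluoride (TBAF, AcOH, THF) would remove both silyl groups from 11 to give the cyclobutenone diol 2,3,4-trimethoxy-4-[(2S,4S)-4-hydroxy-2-(2-hydroxy-6-methoxyphenyl)-3,4-dihydro-2H-pyran-6-yl]cyclobut-2-en-1-one F1.
  - MnO2 would oxidise its allylic alcohol to the pyranone 2,3,4-trimethoxy-4-[(2S)-2-(2-hydroxy-6-methoxyphenyl)-4-oxo-3,4-dihydro-2H-pyran-6-yl]cyclobut-2-en-1-one F2.
  - Heating F2 in toluene should open it to the dienylketene F3, which closes on the α-carbon of the vinylogous ester to the diketo tautomer F4 and enolises directly to 16.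
  - There is then no benzylic leaving group in the product, and no oxidation is needed after ring A exists. The price is that desilylation and oxidation are run on the more delicate cyclobutenone.

Step 5.
- Risk: deprotonation at the wrong site, either on ring B ortho to the methoxyl or at the benzylic C2–H, the latter with loss of configuration. Incomplete metalation and double addition to the squarate are further risks, because the step relies on a kinetic preference for the enol ether C–H.
- Fallback: the carbanion is placed at C6 by a sulfone, setting out from 7 and returning at 11.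
  - Benzenesulfinic acid (CH2Cl2, rt) is added across the enol ether of 7 to give the anomeric sulfone (2S,4S)-2-[2-methoxy-6-(triisopropylsilyloxy)phenyl]-6-(phenylsulfonyl)-4-(triisopropylsilyloxy)tetrahydro-2H-pyran F5.
  - LiN(iPr)2 at −78 °C removes the proton α to both sulfur and the ring oxygen, by far the most acidic site. The anion is added to 8 and the alkoxide is methylated with MeOTf to give the sulfonyl cyclobutenone adduct F6.
  - DBU then eliminates benzenesulfinic acid across C5–C6 to restore the enol ether as 11.

Step 2.
- Risk: low reactivity and poor facial discrimination, because the aldehyde is flanked by two ortho substituents that hinder binding to the catalyst. Partial loss of configuration during the acid cyclisation through ionisation of the electron-rich benzylic C–O bond is a second risk.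
- Fallback: C2 is set by a stoichiometric chiral reagent, setting out from 2 and returning at 5.
  - The diisopinocampheylboron enolate of (E)-4-chlorobut-3-en-2-one (Ipc2BCl, iPr2NEt, Et2O, −78 °C, the antipode of the reagent chosen to give the S carbinol) is added to 2 to give the aldol (S,E)-1-chloro-5-hydroxy-5-[2-methoxy-6-(triisopropylsilyloxy)phenyl]pent-1-en-3-one F7.
  - F7 is cyclised by conjugate addition and elimination of chloride (Me3SiOTf, iPr2NEt, CH2Cl2) to give 5.

Step 8.
- Risk: oxidation of the electron-rich phenols, especially the para-methoxyphenol of ring A, in competition with oxidation of the benzylic alcohol. Stalling through adsorption of the polyphenol on the oxidant is also possible.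
- Fallback: the phenols are masked during the oxidation, setting out from 15 and returning at 16.
  - Both phenols are acetylated selectively through their phenoxides (Ac2O, aqueous NaHCO3, 0 °C) to give the diacetate alcohol (2S,4S)-2-(2-acetoxy-6-methoxyphenyl)-4-hydroxy-6,7,8-trimethoxychroman-5-yl acetate F8.
  - Dess–Martin oxidation gives the diacetate ketone (S)-2-(2-acetoxy-6-methoxyphenyl)-6,7,8-trimethoxy-4-oxochroman-5-yl acetate F9.
  - The aryl acetates are cleaved with NH4OAc in aqueous MeOH at rt, conditions mild enough to spare C2, to give 16.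

## Further compounds

F1 | step 6 | 2,3,4-trimethoxy-4-[(2S,4S)-4-hydroxy-2-(2-hydroxy-6-methoxyphenyl)-3,4-dihydro-2H-pyran-6-yl]cyclobut-2-en-1-one | COc1cccc(O)c1[C@@H]1C[C@H](O)C=C(O1)C1(OC)C(OC)=C(OC)C1=O
F2 | step 6 | 2,3,4-trimethoxy-4-[(2S)-2-(2-hydroxy-6-methoxyphenyl)-4-oxo-3,4-dihydro-2H-pyran-6-yl]cyclobut-2-en-1-one | COc1cccc(O)c1[C@@H]1CC(=O)C=C(O1)C1(OC)C(OC)=C(OC)C1=O
F3 | step 6 | (3Z)-2,3,4-trimethoxy-4-[(2S)-2-(2-hydroxy-6-methoxyphenyl)-4-oxo-3,4-dihydro-2H-pyran-6-yl]buta-1,3-dien-1-one | COc1cccc(O)c1[C@@H]1CC(=O)C=C(O1)/C(OC)=C(OC)\C(OC)=C=O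
F4 | step 6 | (2S)-2-(2-hydroxy-6-methoxyphenyl)-6,7,8-trimethoxy-2,3-dihydro-4H-chromene-4,5(4aH)-dione | COc1cccc(O)c1[C@@H]1CC(=O)C2C(=O)C(OC)=C(OC)C(OC)=C2O1
F5 | step 5 | (2S,4S)-2-[2-methoxy-6-(triisopropylsilyloxy)phenyl]-6-(phenylsulfonyl)-4-(triisopropylsilyloxy)tetrahydro-2H-pyran (both C6 epimers) | COc1cccc(O[Si](C(C)C)(C(C)C)C(C)C)c1[C@@H]1C[C@H](O[Si](C(C)C)(C(C)C)C(C)C)CC(O1)S(=O)(=O)c1ccccc1
F6 | step 5 | 2,3,4-trimethoxy-4-[(4S,6S)-6-[2-methoxy-6-(triisopropylsilyloxy)phenyl]-2-(phenylsulfonyl)-4-(triisopropylsilyloxy)tetrahydro-2H-pyran-2-yl]cyclobut-2-en-1-one (epimer mixture) | COc1cccc(O[Si](C(C)C)(C(C)C)C(C)C)c1[C@@H]1C[C@H](O[Si](C(C)C)(C(C)C)C(C)C)CC(O1)(S(=O)(=O)c1ccccc1)C1(OC)C(OC)=C(OC)C1=O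
F7 | step 2 | (S,E)-1-chloro-5-hydroxy-5-[2-methoxy-6-(triisopropylsilyloxy)phenyl]pent-1-en-3-one | COc1cccc(O[Si](C(C)C)(C(C)C)C(C)C)c1[C@@H](O)CC(=O)/C=C/Cl
F8 | step 8 | (2S,4S)-2-(2-acetoxy-6-methoxyphenyl)-4-hydroxy-6,7,8-trimethoxychroman-5-yl acetate | COc1cccc(OC(C)=O)c1[C@@H]1C[C@H](O)c2c(OC(C)=O)c(OC)c(OC)c(OC)c2O1
F9 | step 8 | (S)-2-(2-acetoxy-6-methoxyphenyl)-6,7,8-trimethoxy-4-oxochroman-5-yl acetate | COc1cccc(OC(C)=O)c1[C@@H]1CC(=O)c2c(OC(C)=O)c(OC)c(OC)c(OC)c2O1
A1 | alternative 1 | (S)-2-[2-(benzyloxy)-6-methoxyphenyl]-5,6,7,8-tetramethoxychroman-4-one | COc1cccc(OCc2ccccc2)c1[C@@H]1CC(=O)c2c(OC)c(OC)c(OC)c(OC)c2O1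
A2 | alternative 1 | 3,4,5,6-tetramethoxy-2-(trimethylsilyl)phenyl trifluoromethanesulfonate | COc1c(OC)c(OC)c(OS(=O)(=O)C(F)(F)F)c([Si](C)(C)C)c1OC
A3 | alternative 1 | methyl (S)-3-[2-(benzyloxy)-6-methoxyphenyl]-3-hydroxypropanoate | COc1cccc(OCc2ccccc2)c1[C@@H](O)CC(=O)OC
A4 | alternative 1 | 3,4,5,6-tetramethoxybenzyne | COC1=C(OC)C(OC)=C(OC)C#C1
A5 | alternative 2 | (S)-2-[2-hydroxy-6-(triisopropylsilyloxy)phenyl]-5,6,7,8-tetramethoxychroman-4-one | CC(C)[Si](C(C)C)(C(C)C)Oc1cccc(O)c1[C@@H]1CC(=O)c2c(OC)c(OC)c(OC)c(OC)c2O1
A6 | alternative 2 | (S)-5,6,7,8-tetramethoxy-2-[(triisopropylsilyloxy)ethynyl]chroman-4-one | CC(C)[Si](C(C)C)(C(C)C)OC#C[C@@H]1CC(=O)c2c(OC)c(OC)c(OC)c(OC)c2O1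
A7 | alternative 2 | cyclobut-2-en-1-one | O=C1CC=C1
A8 | alternative 3 | (2S,4S)-2-[2-(benzyloxy)-6-methoxyphenyl]-4,5,6,7,8-pentamethoxychroman | COc1cccc(OCc2ccccc2)c1[C@@H]1C[C@H](OC)c2c(OC)c(OC)c(OC)c(OC)c2O1
A9 | alternative 3 | 2-(dimethoxymethyl)-3,4,5,6-tetramethoxyphenol | COC(OC)c1c(O)c(OC)c(OC)c(OC)c1OC
A10 | alternative 3 | 1-(benzyloxy)-3-methoxy-2-vinylbenzene | COc1cccc(OCc2ccccc2)c1C=C
A11 | alternative 3 | 2,3,4,5-tetramethoxy-6-(methoxymethylene)cyclohexa-2,4-dien-1-one | COC=C1C(=O)C(OC)=C(OC)C(OC)=C1OC
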